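All runs come from a simulation for substances that don't exist, and the scatter is random.

In a one-step world every coupling partner would end as left-handed product, and birch, with partner at 40.0 % of the left-handed and right-handed substrate charged together, would reach that figure, but the earlier runs tell us to expect less.

in all of them: left-handed substrate 0.10 M; right-handed substrate 0.10 M
- winter: coupling partner 0.040 M; protic impurity 0.020 M; temperature 0 °C; run made earlier
- midnight: coupling partner 0.16 M; protic impurity 0.020 M; temperature 20 °C; run made earlier
- birch: coupling partner 0.0800 M; protic impurity 0.0200 M; temperature 5 °C; time 2.5 h
- alder: coupling partner 0.0800 M; protic impurity 0.0200 M; at 5 °C until 80 min, from then on at 35 °C; time 2.5 h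
- maple: coupling partner 0.0800 M; protic impurity 0.0200 M; temperature 35 °C; time 2.5 h

| run | time / min | left-handed product / % | left-handed substrate / % |
|---|---|---|---|
| winter | 30.0 | 6.4 | 42.6 |
| winter | 60.0 | 6.9 | 40.3 |
| winter | 90.0 | 6.0 | 40.3 |
| winter | 120 | 7.3 | 40.6 |
| midnight | 5.00 | 21.0 | 24.7 |
| midnight | 10.0 | 23.6 | 20.6 |
| midnight | 25.0 | 26.3 | 17.3 |
| midnight | 60.0 | 26.5 | 19.1 |

(scatter of a reading: 0.5 percentage points)

- the best flask by amount of left-handed product, in percent of the left-handed substrate and right-handed substrate together charged; "all alike" if 1.5 percentage points covers them all (birch / alder / maple / all alike)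
- amount of left-handed product at the end, in percent of the left-handed substrate and right-handed substrate together charged, birch
- amount of left-handed product at the end, in percent of the left-handed substrate and right-handed substrate together charged, alder
- amount of left-handed product at the end, in percent of the left-handed substrate and right-handed substrate together charged, maple

- coupling partner is single-handed; left-handed substrate and right-handed substrate are mirror images of each other, charged as a racemate, each of them at the stated concentration
- the handed part of coupling partner does not stay in what it makes, so the products of the two hands are mirror images too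

For whoever takes over the bench, this is our own reckoning from the plateaus:

winter: 6.65 % on partner 20.0 % gives 0.333

midnight: 26.4 % on partner 80.0 % gives 0.330

mean 0.331; birch: 0.331 × 40.0 % = 13.2 %

The quantity we carry is the yield per partner, left-handed product at its plateau divided by partner charged, both as fractions of the charge, and it read 0.333 in the winter run and 0.330 in the midnight run, two runs that differ in partner charge as well as in temperature. Birch, alder and maple hold one charge, so expect about 13.2 % in each. The winter run stood at nearly all of its plateau by 30.0 min, earlier than alder's change at 80 min, and it was colder and held less partner than alder, so we expect that warming to touch nothing; leave the bath alone. Maple, at 35 °C, lies above both runs and is our least sure flask.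

The forecast gives 13.4 % for birch, 13.5 % for alder and 13.5 % for maple, hence all alike, holding that “later time adds nothing”; our figure lies slightly lower.

Birch gave 13.7 %, alder 13.7 % and maple 14.1 %, which is all alike. The steps that ran were these:

    2 coupling partner → homo dimer (k = 0.00250 M⁻¹ s⁻¹, Ea = 61.0 kJ mol⁻¹)
    coupling partner + left-handed substrate → left-handed product (k = 0.00890 M⁻¹ s⁻¹, Ea = 62.0 kJ mol⁻¹)
    coupling partner + right-handed substrate → right-handed product (k = 0.00370 M⁻¹ s⁻¹, Ea = 70.0 kJ mol⁻¹)
    coupling partner + protic impurity → quenched reagent (k = 0.0330 M⁻¹ s⁻¹, Ea = 61.0 kJ mol⁻¹)
    left-handed product ⇌ right-handed product (k = 6.40 × 10⁻⁴ s⁻¹, Ea = 85.0 kJ mol⁻¹)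
    (constants at 5 °C)

At the end of birch the coupling partner, the limiting reagent, stood at 0.0063 % of its charge while 63 % of the left-handed substrate remained, and birch's yield per partner reads 0.342. The neighbour of birch charged with 0.32 M of partner, 160 % of the charge, is promised 53.0 % by 0.331, but that flask holds 39.1 %, a yield per partner of 0.244.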